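**Strategy.** Everything rests on cutting the benzene ring (ring A: C3a, C4, C5, C6, C7, C7a) away from the lactone (ring B: C1, O2, C3, C3a, C7a). Ring B is kept as an enantiopure butenolide. Its C3a=C7a alkene is the olefinic end of a vinylketene, and the 1,3-related oxygens on C5 and C7 with hydrogen on C6 are traced to a siloxyalkyne and to the ketene carbonyl. One operation forms C4–C5, C6–C7 and C7–C7a, closes ring A and leaves C7–OH free beside C5–OTIPS for selective methylation. The precursor is a (5S)-4-(diazoacetyl)butenolide bearing the complete side chain, with the C10' ketone as a dioxolane and the (13'S)-alcohol as a TBS ether.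

Key step: step 11

Assumption: (triisopropylsilyloxy)ethyne 17 is taken as a purchasable specialty reagent (TIPS ynol ethers are storable liquids made by O-silylation of lithium ynolates), so its preparation is not counted.

Numbering: ring atoms carry phthalide numbers (C1 carbonyl, O2, C3, C3a, C4 to C7, C7a) from step 11 on. Side-chain atoms are primed.

Step 1
Reactants: 1 (S)-γ-valerolactone [(5S)-5-methyloxolan-2-one]
Product: 2 (4S)-4-hydroxy-N-methoxy-N-methylpentanamide
Conditions: MeNH(OMe)·HCl, AlMe3, CH2Cl2, 0 °C to rt; aq. potassium sodium tartrate; used crude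
Reagents that add atoms: N,O-dimethylhydroxylamine hydrochloride, CNOC.Cl
Why: Weinreb aminolysis of the lactone by the aluminium amide breaks only the acyl C–O bond, so the carbinol carbon (future C13') keeps its (S) configuration.

Step 2
Reactants: 2 (4S)-4-hydroxy-N-methoxy-N-methylpentanamide
Product: 3 (4S)-4-(tert-butyldimethylsilyloxy)-N-methoxy-N-methylpentanamide
Conditions: TBSCl, imidazole, DMF, rt
Reagents that add atoms: tert-butyldimethylsilyl chloride, CC(C)(C)[Si](C)(C)Cl
Why: Imidazole-promoted O-silylation caps the alcohol before it can relactonise and makes no bond change at the stereocentre.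

Step 3
Reactants: 4 1-bromo-8-chlorooctane; 3 (4S)-4-(tert-butyldimethylsilyloxy)-N-methoxy-N-methylpentanamide
Product: 6 (2S)-2-(tert-butyldimethylsilyloxy)-13-chlorotridecan-5-one, via 8-chlorooctylmagnesium bromide 5 (not isolated)
Conditions: 4, Mg, THF, 25–30 °C; then 3, THF, 0 °C; aq. NH4Cl
Reagents that add atoms: none
Why: Magnesium inserts into the weaker C–Br bond and spares C–Cl, and the Weinreb ketone synthesis halts at the chelated tetrahedral adduct so that no tertiary alcohol can form.

Step 4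
Reactants: 6 (2S)-2-(tert-butyldimethylsilyloxy)-13-chlorotridecan-5-one
Product: 7 2-(8-chlorooctyl)-2-[(3S)-3-(tert-butyldimethylsilyloxy)butyl]-1,3-dioxolane
Conditions: TMSOCH2CH2OTMS, TMSOTf (5 mol %), CH2Cl2, −78 to −20 °C; pyridine quench
Reagents that add atoms: 1,2-bis(trimethylsilyloxy)ethane, C[Si](C)(C)OCCO[Si](C)(C)C
Why: Noyori ketalisation is driven by formation of hexamethyldisiloxane under aprotic conditions, so neither water nor protic acid is present to cleave the secondary TBS ether.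

Step 5
Reactants: 7 2-(8-chlorooctyl)-2-[(3S)-3-(tert-butyldimethylsilyloxy)butyl]-1,3-dioxolane; 8 methyl (S)-glycidate [methyl (2S)-oxirane-2-carboxylate]
Product: 10 methyl (2S,15S)-15-(tert-butyldimethylsilyloxy)-12,12-(ethylenedioxy)-2-hydroxyhexadecanoate, via chain alkylmagnesium chloride 9 (not isolated)
Conditions: 7, Mg (I2-activated), THF, 65 °C; then CuI (10 mol %), 8, THF, −40 °C; aq. NH4Cl
Reagents that add atoms: none
Why: In this copper-catalysed Grignard opening of a glycidic ester the organocopper species attacks the unsubstituted epoxide carbon by SN2 faster than the ester at −40 °C, so the C2–O bond is untouched and the (S)-carbinol (future C3) is carried over from 8.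

Step 6
Reactants: 10 methyl (2S,15S)-15-(tert-butyldimethylsilyloxy)-12,12-(ethylenedioxy)-2-hydroxyhexadecanoate
Product: 11 methyl (2S,15S)-2-acetoxy-15-(tert-butyldimethylsilyloxy)-12,12-(ethylenedioxy)hexadecanoate
Conditions: Ac2O, pyridine, DMAP (cat.), CH2Cl2, 0 °C to rt
Reagents that add atoms: acetic anhydride, CC(=O)OC(C)=O
Why: DMAP-catalysed O-acylation installs the two carbons that become C1 and C7a, and these weak bases do not enolise the α-oxygenated ester.

Step 7
Reactants: 11 methyl (2S,15S)-2-acetoxy-15-(tert-butyldimethylsilyloxy)-12,12-(ethylenedioxy)hexadecanoate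
Product: 12 (5S)-5-[(13S)-13-(tert-butyldimethylsilyloxy)-10,10-(ethylenedioxy)tetradecyl]-4-hydroxyfuran-2(5H)-one
Conditions: LiN(SiMe3)2 (2.5 equiv), THF, −78 to 0 °C; cold 0.5 M HCl to pH 3, rapid extraction
Reagents that add atoms: none
Why: In this Dieckmann condensation the hindered amide removes the exposed acetyl proton kinetically, the enolate closes on the methyl ester, and the second equivalent of base stores the product as its tetronate anion, in which C5–H is no longer acidic, so the (S) centre is kept.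

Step 8
Reactants: 12 (5S)-5-[(13S)-13-(tert-butyldimethylsilyloxy)-10,10-(ethylenedioxy)tetradecyl]-4-hydroxyfuran-2(5H)-one
Product: 13 (2S)-2-[(13S)-13-(tert-butyldimethylsilyloxy)-10,10-(ethylenedioxy)tetradecyl]-5-oxo-2,5-dihydrofuran-3-yl trifluoromethanesulfonate
Conditions: Tf2O, 2,6-lutidine, CH2Cl2, −78 °C; cold wash, short silica plug, used at once
Reagents that add atoms: trifluoromethanesulfonic anhydride, O=S(=O)(OS(=O)(=O)C(F)(F)F)C(F)(F)F
Why: O-sulfonylation of the vinylogous acid needs only 2,6-lutidine, a base strong enough for the tetronic acid but too weak to remove the γ-hydrogen of the triflate at −78 °C.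

Step 9
Reactants: 13 (2S)-2-[(13S)-13-(tert-butyldimethylsilyloxy)-10,10-(ethylenedioxy)tetradecyl]-5-oxo-2,5-dihydrofuran-3-yl trifluoromethanesulfonate
Product: 14 (2S)-2-[(13S)-13-(tert-butyldimethylsilyloxy)-10,10-(ethylenedioxy)tetradecyl]-5-oxo-2,5-dihydrofuran-3-carboxylic acid
Conditions: Pd(PPh3)4 (5 mol %), CO (1 atm), KOAc, H2O, DMF, rt; cold work-up at pH 3–4, dried azeotropically, used at once
Reagents that add atoms: carbon monoxide, [C-]#[O+]; water, O
Why: In this palladium-catalysed hydroxycarbonylation of a vinyl triflate the electron-poor C–OTf bond adds to zerovalent palladium at room temperature, CO inserts, the acyl complex is hydrolysed, and the product rests as its carboxylate, which lowers the acidity of the γ-hydrogen.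

Step 10
Reactants: 14 (2S)-2-[(13S)-13-(tert-butyldimethylsilyloxy)-10,10-(ethylenedioxy)tetradecyl]-5-oxo-2,5-dihydrofuran-3-carboxylic acid
Product: 16 (5S)-5-[(13S)-13-(tert-butyldimethylsilyloxy)-10,10-(ethylenedioxy)tetradecyl]-4-(diazoacetyl)furan-2(5H)-one, via acid chloride 15 (not isolated)
Conditions: 1-chloro-N,N,2-trimethylprop-1-en-1-amine (1.0 equiv), CH2Cl2, 0 °C; then CaO, CH2N2 (1.1 equiv, Et2O, added slowly), −20 to 0 °C; kept cold, dilute and dark
Reagents that add atoms: diazomethane, C=[N+]=[N-]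
Why: In this Arndt–Eistert-type acylation of diazomethane the α-chloroenamine forms the acid chloride without releasing HCl (ketal and TBS ether survive) and CaO takes up the HCl of the acylation, so about one equivalent of diazomethane suffices and none is left over for 1,3-dipolar cycloaddition to the doubly activated ring alkene.

Step 11
Reactants: 16 (5S)-5-[(13S)-13-(tert-butyldimethylsilyloxy)-10,10-(ethylenedioxy)tetradecyl]-4-(diazoacetyl)furan-2(5H)-one; 17 (triisopropylsilyloxy)ethyne
Product: 22 (3S)-3-[(13S)-13-(tert-butyldimethylsilyloxy)-10,10-(ethylenedioxy)tetradecyl]-7-hydroxy-5-(triisopropylsilyloxy)-2-benzofuran-1(3H)-one, via vinylketene 18 (not isolated), via 4-vinylcyclobutenone 19 (not isolated), via dienylketene 20 (not isolated), via cyclohexadienone 21 (not isolated)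
Conditions: 17 (2.5 equiv), degassed ClCH2CH2Cl (0.1 M), hν (medium-pressure Hg lamp, Pyrex filter), 20 °C until 16 is consumed; then 80 °C in the dark
Reagents that add atoms: none
Why: Light expels N2 from 16 and C3a migrates to the former diazo carbon C4 (Wolff rearrangement) to give vinylketene 18, whose electrophilic carbon C7 is attacked by the nucleophilic CH terminus of 17, so the (2+2) cycloaddition forms C6–C7 and C4–C5 and gives 4-vinylcyclobutenone 19. On warming, 19 opens by reversible 4π electrocyclic cleavage of C4–C7 to dienylketene 20, and only the isomer with C3a and C6 cis about C4=C5 can go on. Ring A closes by 6π electrocyclisation (C7–C7a) to cyclohexadienone 21, which enolises irreversibly because its C7a hydrogen lies between two carbonyl groups. The closest known reaction type is the Danheiser benzannulation of α,β-unsaturated and heteroaryl α-diazo ketones with siloxyalkynes; no new stereocentre remains in 22 (C4 of 19 and C7a of 21 are flattened) and C3 is a spectator in a medium free of acid and base. The selectivities needed are the orientation of the (2+2) step, secured by the polarity of the O-silyl ynol ether, and excitation of the diazo ketone chromophore alone, secured by Pyrex-filtered light that avoids the short-wavelength bands driving enone–alkyne photocycloaddition.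

Step 12
Reactants: 22 (3S)-3-[(13S)-13-(tert-butyldimethylsilyloxy)-10,10-(ethylenedioxy)tetradecyl]-7-hydroxy-5-(triisopropylsilyloxy)-2-benzofuran-1(3H)-one
Product: 23 (3S)-3-[(13S)-13-(tert-butyldimethylsilyloxy)-10,10-(ethylenedioxy)tetradecyl]-7-methoxy-5-(triisopropylsilyloxy)-2-benzofuran-1(3H)-one
Conditions: MeI, K2CO3, dry acetone, 40 °C
Reagents that add atoms: iodomethane, CI
Why: In this Williamson-type O-methylation carbonate ionises the only free phenol (C7) while C5 stays masked by the bulky TIPS group and the C3 hydrogen of the phthalide is far too weakly acidic to be touched, so site and configuration are secure.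

Step 13
Reactants: 23 (3S)-3-[(13S)-13-(tert-butyldimethylsilyloxy)-10,10-(ethylenedioxy)tetradecyl]-7-methoxy-5-(triisopropylsilyloxy)-2-benzofuran-1(3H)-one
Product: 24 (3S)-5-hydroxy-3-[(13S)-13-hydroxy-10-oxotetradecyl]-7-methoxy-2-benzofuran-1(3H)-one (CNP0341577.2)
Conditions: 48% aq. HF, MeCN, 0 °C to rt; NaHCO3 work-up
Reagents that add atoms: water, O
Why: In this global deprotection HF cleaves both Si–O bonds (strong Si–F bond) and the aqueous acid hydrolyses the dioxolane, while the phthalide, the aryl methyl ether and both stereocentres, at which no bond is broken, are inert.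

**Compound list**

1 | (S)-γ-valerolactone [(5S)-5-methyloxolan-2-one] | C[C@H]1CCC(=O)O1 | starting material
2 | (4S)-4-hydroxy-N-methoxy-N-methylpentanamide | CON(C)C(=O)CC[C@H](C)O | intermediate
3 | (4S)-4-(tert-butyldimethylsilyloxy)-N-methoxy-N-methylpentanamide | CON(C)C(=O)CC[C@H](C)O[Si](C)(C)C(C)(C)C | intermediate
4 | 1-bromo-8-chlorooctane | ClCCCCCCCCBr | starting material
5 | 8-chlorooctylmagnesium bromide | ClCCCCCCCC[Mg]Br | intermediate
6 | (2S)-2-(tert-butyldimethylsilyloxy)-13-chlorotridecan-5-one | ClCCCCCCCCC(=O)CC[C@H](C)O[Si](C)(C)C(C)(C)C | intermediate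
7 | 2-(8-chlorooctyl)-2-[(3S)-3-(tert-butyldimethylsilyloxy)butyl]-1,3-dioxolane | ClCCCCCCCCC1(OCCO1)CC[C@H](C)O[Si](C)(C)C(C)(C)C | intermediate
8 | methyl (S)-glycidate [methyl (2S)-oxirane-2-carboxylate] | COC(=O)[C@@H]1CO1 | starting material
9 | (8-{2-[(3S)-3-(tert-butyldimethylsilyloxy)butyl]-1,3-dioxolan-2-yl}octyl)magnesium chloride | Cl[Mg]CCCCCCCCC1(OCCO1)CC[C@H](C)O[Si](C)(C)C(C)(C)C | intermediate
10 | methyl (2S,15S)-15-(tert-butyldimethylsilyloxy)-12,12-(ethylenedioxy)-2-hydroxyhexadecanoate | COC(=O)[C@@H](O)CCCCCCCCCC1(OCCO1)CC[C@H](C)O[Si](C)(C)C(C)(C)C | intermediate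
11 | methyl (2S,15S)-2-acetoxy-15-(tert-butyldimethylsilyloxy)-12,12-(ethylenedioxy)hexadecanoate | COC(=O)[C@@H](OC(C)=O)CCCCCCCCCC1(OCCO1)CC[C@H](C)O[Si](C)(C)C(C)(C)C | intermediate
12 | (5S)-5-[(13S)-13-(tert-butyldimethylsilyloxy)-10,10-(ethylenedioxy)tetradecyl]-4-hydroxyfuran-2(5H)-one | OC1=CC(=O)O[C@H]1CCCCCCCCCC2(OCCO2)CC[C@H](C)O[Si](C)(C)C(C)(C)C | intermediate
13 | (2S)-2-[(13S)-13-(tert-butyldimethylsilyloxy)-10,10-(ethylenedioxy)tetradecyl]-5-oxo-2,5-dihydrofuran-3-yl trifluoromethanesulfonate | FC(F)(F)S(=O)(=O)OC1=CC(=O)O[C@H]1CCCCCCCCCC2(OCCO2)CC[C@H](C)O[Si](C)(C)C(C)(C)C | intermediate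
14 | (2S)-2-[(13S)-13-(tert-butyldimethylsilyloxy)-10,10-(ethylenedioxy)tetradecyl]-5-oxo-2,5-dihydrofuran-3-carboxylic acid | OC(=O)C1=CC(=O)O[C@H]1CCCCCCCCCC2(OCCO2)CC[C@H](C)O[Si](C)(C)C(C)(C)C | intermediate
15 | (2S)-2-[(13S)-13-(tert-butyldimethylsilyloxy)-10,10-(ethylenedioxy)tetradecyl]-5-oxo-2,5-dihydrofuran-3-carbonyl chloride | ClC(=O)C1=CC(=O)O[C@H]1CCCCCCCCCC2(OCCO2)CC[C@H](C)O[Si](C)(C)C(C)(C)C | intermediate
16 | (5S)-5-[(13S)-13-(tert-butyldimethylsilyloxy)-10,10-(ethylenedioxy)tetradecyl]-4-(diazoacetyl)furan-2(5H)-one | [N-]=[N+]=CC(=O)C1=CC(=O)O[C@H]1CCCCCCCCCC2(OCCO2)CC[C@H](C)O[Si](C)(C)C(C)(C)C | intermediate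
17 | (triisopropylsilyloxy)ethyne | C#CO[Si](C(C)C)(C(C)C)C(C)C | starting material
18 | (5S)-5-[(13S)-13-(tert-butyldimethylsilyloxy)-10,10-(ethylenedioxy)tetradecyl]-4-(2-oxoethenyl)furan-2(5H)-one (vinylketene) | O=C=CC1=CC(=O)O[C@H]1CCCCCCCCCC2(OCCO2)CC[C@H](C)O[Si](C)(C)C(C)(C)C | intermediate
19 | (5S)-5-[(13S)-13-(tert-butyldimethylsilyloxy)-10,10-(ethylenedioxy)tetradecyl]-4-[4-oxo-2-(triisopropylsilyloxy)cyclobut-2-en-1-yl]furan-2(5H)-one (both epimers at the ring CH) | O=C1C=C(O[Si](C(C)C)(C(C)C)C(C)C)C1C2=CC(=O)O[C@H]2CCCCCCCCCC3(OCCO3)CC[C@H](C)O[Si](C)(C)C(C)(C)C | intermediate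
20 | (5S)-5-[(13S)-13-(tert-butyldimethylsilyloxy)-10,10-(ethylenedioxy)tetradecyl]-4-[(1E)-4-oxo-2-(triisopropylsilyloxy)buta-1,3-dien-1-yl]furan-2(5H)-one (dienylketene) | O=C=C/C(O[Si](C(C)C)(C(C)C)C(C)C)=C\C1=CC(=O)O[C@H]1CCCCCCCCCC2(OCCO2)CC[C@H](C)O[Si](C)(C)C(C)(C)C | intermediate
21 | (3S)-3-[(13S)-13-(tert-butyldimethylsilyloxy)-10,10-(ethylenedioxy)tetradecyl]-5-(triisopropylsilyloxy)-3,7a-dihydro-2-benzofuran-1,7-dione (C7a undefined) | O=C1C=C(O[Si](C(C)C)(C(C)C)C(C)C)C=C2C1C(=O)O[C@H]2CCCCCCCCCC3(OCCO3)CC[C@H](C)O[Si](C)(C)C(C)(C)C | intermediate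
22 | (3S)-3-[(13S)-13-(tert-butyldimethylsilyloxy)-10,10-(ethylenedioxy)tetradecyl]-7-hydroxy-5-(triisopropylsilyloxy)-2-benzofuran-1(3H)-one | Oc1cc(O[Si](C(C)C)(C(C)C)C(C)C)cc2c1C(=O)O[C@H]2CCCCCCCCCC3(OCCO3)CC[C@H](C)O[Si](C)(C)C(C)(C)C | intermediate
23 | (3S)-3-[(13S)-13-(tert-butyldimethylsilyloxy)-10,10-(ethylenedioxy)tetradecyl]-7-methoxy-5-(triisopropylsilyloxy)-2-benzofuran-1(3H)-one | COc1cc(O[Si](C(C)C)(C(C)C)C(C)C)cc2c1C(=O)O[C@H]2CCCCCCCCCC3(OCCO3)CC[C@H](C)O[Si](C)(C)C(C)(C)C | intermediate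
24 | (3S)-5-hydroxy-3-[(13S)-13-hydroxy-10-oxotetradecyl]-7-methoxy-2-benzofuran-1(3H)-one | COc1cc(O)cc2c1C(=O)O[C@H]2CCCCCCCCCC(=O)CC[C@H](C)O | target

**Count.** Total steps: 13. Longest linear sequence: 13 steps (1 to 24); 4, 8 and 17 enter as bought.

**Steps most likely to fail**

1. Step 11.
- What may go wrong:
  - Light-driven (2+2) addition of the alkyne to the excited ring alkene.
  - Dimerisation of the electron-poor vinylketene, or its capture by moisture or by the product phenol, before the alkyne reaches it.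
  - Stalling at the four-membered ring, because the 6π closure must end on a carbonyl-bearing carbon. No close model with a lactone-borne vinylketene exists.
- Fallback: ring A by Diels–Alder aromatisation instead of ketene chemistry, setting out from 10 and coming back at 24. Silylation of 10 (TBSCl, imidazole, DMF) should give the bis-TBS ester F1. Reduction with i-Bu2AlH in toluene at −78 °C should give the α-silyloxy aldehyde F2. The Ohira–Bestmann reagent with K2CO3 in MeOH should give the terminal alkyne F3, and n-BuLi followed by ClCO2Me the ynoate F4. Heating F4 with 1,1-dimethoxy-3-(trimethylsilyloxy)buta-1,3-diene in toluene (110–140 °C) should place the nucleophilic CH2 end of the diene on the β-carbon of the ynoate and give the cyclohexadiene adduct F5. This aromatises with loss of methoxytrimethylsilane to the 4-hydroxy-6-methoxybenzoate F6. 48% aq. HF in MeCN then removes both TBS groups and the dioxolane, and the freed benzylic alcohol lactonises onto the neighbouring ester to give 24.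

2. Step 10.
- What may go wrong:
  - 1,3-Dipolar addition of diazomethane across the doubly activated ring alkene.
  - Protonation of the diazo ketone by HCl that is not scavenged in time.
  - Loss of configuration at the γ-carbon on the basic solid.
- Fallback: isocyanide homologation without any diazoalkane, setting out from 14 by way of 15 and coming back at 16. Acid chloride 15 is treated with (isocyanoimino)triphenylphosphorane in CH2Cl2, and insertion of the isocyanide carbon into the C–Cl bond (Nef isocyanide reaction) should give the keto imidoyl chloride phosphazine F7. Water cleaves the P=N bond to the α-keto hydrazonoyl chloride F8. One equivalent of i-Pr2NEt at −20 °C removes HCl, and the C-acyl nitrile imine tautomerises to 16.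

3. Step 9.
- What may go wrong:
  - Hydrolytic loss of the sulfonate, by attack of water or acetate at the ring carbon or at sulfur, before oxidative addition.
  - Base-induced epimerisation at the γ-carbon.
- Fallback: base-free carbon–carbon coupling followed by oxidation, setting out from 13 and coming back at 14. Stille coupling of 13 with Bu3SnCH=CH2 (Pd(PPh3)4, LiCl, THF, 50 °C) should give the 4-vinylbutenolide F9. Johnson–Lemieux cleavage (OsO4 cat., NaIO4, dioxane/H2O) of the more electron-rich terminal alkene should give the 4-formylbutenolide F10. Pinnick oxidation (NaClO2, NaH2PO4, 2-methylbut-2-ene, t-BuOH/H2O) then gives 14 under weakly acidic conditions.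

**Further compounds**

F1 | step 11 | methyl (2S,15S)-2,15-bis(tert-butyldimethylsilyloxy)-12,12-(ethylenedioxy)hexadecanoate | COC(=O)[C@@H](O[Si](C)(C)C(C)(C)C)CCCCCCCCCC1(OCCO1)CC[C@H](C)O[Si](C)(C)C(C)(C)C
F2 | step 11 | (2S,15S)-2,15-bis(tert-butyldimethylsilyloxy)-12,12-(ethylenedioxy)hexadecanal | O=C[C@@H](O[Si](C)(C)C(C)(C)C)CCCCCCCCCC1(OCCO1)CC[C@H](C)O[Si](C)(C)C(C)(C)C
F3 | step 11 | (3S,16S)-3,16-bis(tert-butyldimethylsilyloxy)-13,13-(ethylenedioxy)heptadec-1-yne | C#C[C@@H](O[Si](C)(C)C(C)(C)C)CCCCCCCCCC1(OCCO1)CC[C@H](C)O[Si](C)(C)C(C)(C)C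
F4 | step 11 | methyl (4S,17S)-4,17-bis(tert-butyldimethylsilyloxy)-14,14-(ethylenedioxy)octadec-2-ynoate | COC(=O)C#C[C@@H](O[Si](C)(C)C(C)(C)C)CCCCCCCCCC1(OCCO1)CC[C@H](C)O[Si](C)(C)C(C)(C)C
F5 | step 11 | methyl 2-[(1S,14S)-1,14-bis(tert-butyldimethylsilyloxy)-11,11-(ethylenedioxy)pentadecyl]-6,6-dimethoxy-4-(trimethylsilyloxy)cyclohexa-1,4-diene-1-carboxylate | COC(=O)C1=C([C@@H](O[Si](C)(C)C(C)(C)C)CCCCCCCCCC2(OCCO2)CC[C@H](C)O[Si](C)(C)C(C)(C)C)CC(O[Si](C)(C)C)=CC1(OC)OC
F6 | step 11 | methyl 2-[(1S,14S)-1,14-bis(tert-butyldimethylsilyloxy)-11,11-(ethylenedioxy)pentadecyl]-4-hydroxy-6-methoxybenzoate | COC(=O)c1c(OC)cc(O)cc1[C@@H](O[Si](C)(C)C(C)(C)C)CCCCCCCCCC2(OCCO2)CC[C@H](C)O[Si](C)(C)C(C)(C)C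
F7 | step 10 | (5S)-5-[(13S)-13-(tert-butyldimethylsilyloxy)-10,10-(ethylenedioxy)tetradecyl]-4-{chloro[(triphenylphosphoranylidene)hydrazinylidene]acetyl}furan-2(5H)-one | O=C(C(Cl)=NN=P(c1ccccc1)(c1ccccc1)c1ccccc1)C1=CC(=O)O[C@H]1CCCCCCCCCC2(OCCO2)CC[C@H](C)O[Si](C)(C)C(C)(C)C
F8 | step 10 | (5S)-5-[(13S)-13-(tert-butyldimethylsilyloxy)-10,10-(ethylenedioxy)tetradecyl]-4-[chloro(hydrazinylidene)acetyl]furan-2(5H)-one | NN=C(Cl)C(=O)C1=CC(=O)O[C@H]1CCCCCCCCCC2(OCCO2)CC[C@H](C)O[Si](C)(C)C(C)(C)C
F9 | step 9 | (5S)-5-[(13S)-13-(tert-butyldimethylsilyloxy)-10,10-(ethylenedioxy)tetradecyl]-4-ethenylfuran-2(5H)-one | C=CC1=CC(=O)O[C@H]1CCCCCCCCCC2(OCCO2)CC[C@H](C)O[Si](C)(C)C(C)(C)C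
F10 | step 9 | (2S)-2-[(13S)-13-(tert-butyldimethylsilyloxy)-10,10-(ethylenedioxy)tetradecyl]-5-oxo-2,5-dihydrofuran-3-carbaldehyde | O=CC1=CC(=O)O[C@H]1CCCCCCCCCC2(OCCO2)CC[C@H](C)O[Si](C)(C)C(C)(C)C
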